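The cyclohexane ring is disconnected at C4–C5 and C7–C7a (indene numbering), a [3+3] union. The key step exploits that both C7a and C4 hang on C3a, the β-carbon of the five-ring enone (C2=O, C3=C3a): C7a is the electrophilic β-carbon of a 3,4-dimethylcyclopentadienone generated from a 4-bromo enone, and C4 is its nucleophilic vinylogous methyl group. A malonate bearing a formylmethyl arm adds to C7a, then the methyl group condenses with the aldehyde, so both ring bonds form in one pot from two small achiral fragments. The C4 oxygen comes later by dienol ether oxidation; a lipase resolution supplies the enantiomer; the trienoate is attached last.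

Key step: step 4

Remark: positions are numbered as in 1H-indene (C1 side chain, C2 ketone, C4 acyloxy group, C7 carboxyl group, C7a methyl group).
Remark: the C1 configuration of the target is assumed to be the thermodynamically preferred one at this enolisable centre (side chain trans to the larger C7 substituent on C7a, cis to the methyl group).
Remark: 4, 5, 7 and 8 are racemic or stereochemically undefined; 9, 10 and 14 to 16 are racemic and are written as the enantiomer that is carried on; 17 is written as both enantiomers.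

Step 1
Reactants: 1 tert-butyl methyl propanedioate
Product: 2 1-tert-butyl 3-methyl 2-(prop-2-en-1-yl)propanedioate
Conditions: NaH, THF, 0 °C; allyl bromide, 0 °C to rt
Reagents that add atoms: allyl bromide C=CCBr
Why: C-alkylation of the sodium malonate enolate (SN2) with a slight deficit of the halide should stop at the monoallyl stage.

Step 2
Reactants: 2 1-tert-butyl 3-methyl 2-(prop-2-en-1-yl)propanedioate
Product: 3 1-tert-butyl 3-methyl 2-(2-oxoethyl)propanedioate
Conditions: O3, CH2Cl2, −78 °C; then Me2S, −78 °C to rt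
Reagents that add atoms: ozone [O-][O+]=O
Why: Ozonolysis with reductive work-up cleaves the only alkene to the aldehyde.

Step 3
Reactants: 4 3,4-dimethylcyclopent-2-en-1-one (racemic)
Product: 5 4-bromo-3,4-dimethylcyclopent-2-en-1-one (racemic; used crude)
Conditions: N-bromosuccinimide, AIBN (cat.), PhCF3, 80 °C
Reagents that add atoms: N-bromosuccinimide O=C1CCC(=O)N1Br
Why: Wohl–Ziegler bromination: hydrogen abstraction at C4 gives the tertiary radical that is allylic and vinylogous to the carbonyl group, and bromine transfer to this γ-carbon keeps the enone conjugated.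

Step 4
Reactants: 5 4-bromo-3,4-dimethylcyclopent-2-en-1-one, 3 1-tert-butyl 3-methyl 2-(2-oxoethyl)propanedioate
Product: 8 tert-butyl methyl 7a-methyl-2-oxo-2,6,7,7a-tetrahydro-1H-indene-7,7-dicarboxylate, via 3,4-dimethylcyclopenta-2,4-dien-1-one 6 (not isolated), via keto aldehyde Michael adduct 7 (not isolated)
Conditions: 3 (1.3 equiv), MeCN, −30 °C, DBU added slowly, then rt; then pyrrolidine (cat.), AcOH, 50 °C
Reagents that add atoms: none
Why: DBU eliminates HBr from 5 (E1cB) to the cross-conjugated dienone 6, to which the malonate anion of 3 adds in a Michael reaction at a methyl-bearing β-carbon (the two are equivalent by symmetry), giving keto aldehyde 7 with the new C7–C7a bond; pyrrolidinium acetate then turns the enone into its linear dienamine, whose terminal carbon (the former 3-methyl group, C4) attacks the aldehyde, and loss of water completes the C4–C5 bond. The closest known reactions are the addition of malonates to 4-halocyclopentenones by way of cyclopentadienones and the amine-catalysed intramolecular vinylogous aldol condensation of 3-methylcycloalkenones, together a Robinson-type [3+3] annulation. The six-membered ring closes in the 6-(enolendo)-exo-trig mode. The only lasting new stereocentre, C7a, arises from achiral partners and is racemic (resolved in step 11), and C7 with its two different esters stops being a stereocentre of consequence in step 5. The step needs 1,4-addition to outrun dimerisation of 6, which slow addition of the base to an excess of 3 should secure, and it needs closure at the C4 methyl group rather than at C1: aldolisation at C1 is reversible and would lead to a strained, cross-conjugated bicyclo[3.3.0]octadienone, whereas closure at C4 ends in the unstrained linear dienone.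

Step 5
Reactants: 8 tert-butyl methyl 7a-methyl-2-oxo-2,6,7,7a-tetrahydro-1H-indene-7,7-dicarboxylate
Product: 9 tert-butyl rac-(7R,7aS)-7a-methyl-2-oxo-2,6,7,7a-tetrahydro-1H-indene-7-carboxylate
Conditions: LiCl, H2O, DMSO, 130 °C
Reagents that add atoms: none
Why: Krapcho dealkoxycarbonylation: chloride attacks the methyl ester (SN2 at methyl, not at tert-butyl), the carboxylate loses CO2 and protonation of the ester enolate should give mainly the equatorial ester cis to the angular methyl group (any C7 epimer converges in step 9).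

Step 6
Reactants: 9 tert-butyl rac-(7R,7aS)-7a-methyl-2-oxo-2,6,7,7a-tetrahydro-1H-indene-7-carboxylate
Product: 10 tert-butyl rac-(7R,7aS)-7a-methyl-2-oxo-2,4,5,6,7,7a-hexahydro-1H-indene-7-carboxylate
Conditions: H2 (1 atm), RhCl(PPh3)3 (cat.), benzene–EtOH, rt
Reagents that add atoms: none
Why: Homogeneous hydrogenation with the rhodium chloride phosphine complex should saturate only the less hindered disubstituted C4=C5 bond of the dienone and leave the trisubstituted C3=C3a enone bond.

Step 7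
Reactants: 11 2-methylidenepropane-1,3-diol
Product: 12 2-({[tert-butyl(dimethyl)silyl]oxy}methyl)prop-2-en-1-ol
Conditions: NaH (1 equiv), THF, 0 °C; tert-butyldimethylsilyl chloride, rt
Reagents that add atoms: tert-butyldimethylsilyl chloride CC(C)(C)[Si](C)(C)Cl
Why: O-silylation of the sparingly soluble monosodium alkoxide of the symmetric diol should stop at the monosilyl ether.

Step 8
Reactants: 12 2-({[tert-butyl(dimethyl)silyl]oxy}methyl)prop-2-en-1-ol
Product: 13 {[2-(bromomethyl)prop-2-en-1-yl]oxy}(tert-butyl)dimethylsilane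
Conditions: CBr4, PPh3, CH2Cl2, 0 °C
Reagents that add atoms: tetrabromomethane BrC(Br)(Br)Br
Why: The Appel reaction converts the primary allylic alcohol into the bromide under neutral conditions that spare the silyl ether.

Step 9
Reactants: 10 tert-butyl rac-(7R,7aS)-7a-methyl-2-oxo-2,4,5,6,7,7a-hexahydro-1H-indene-7-carboxylate, 13 {[2-(bromomethyl)prop-2-en-1-yl]oxy}(tert-butyl)dimethylsilane
Product: 15 tert-butyl rac-(1R,7R,7aS)-1-[2-({[tert-butyl(dimethyl)silyl]oxy}methyl)prop-2-en-1-yl]-7a-methyl-2-oxo-2,4,5,6,7,7a-hexahydro-1H-indene-7-carboxylate, via C1 epimer 14 (not isolated)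
Conditions: LiN(iPr)2, THF, −78 °C; 13, −78 to 0 °C; then KOtBu (cat.), tBuOH, rt
Reagents that add atoms: none
Why: Kinetic α′-deprotonation of the enone at C1 and SN2 alkylation of the lithium enolate by the allylic bromide, followed by alkoxide-mediated equilibration, should place the C1 side chain trans to the larger C7 substituent on C7a (cis to the methyl group) and the C7 ester equatorial.

Step 10
Reactants: 15 tert-butyl rac-(1R,7R,7aS)-1-[2-({[tert-butyl(dimethyl)silyl]oxy}methyl)prop-2-en-1-yl]-7a-methyl-2-oxo-2,4,5,6,7,7a-hexahydro-1H-indene-7-carboxylate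
Product: 17 tert-butyl rac-(1R,4S,7R,7aS)-1-[2-({[tert-butyl(dimethyl)silyl]oxy}methyl)prop-2-en-1-yl]-4-hydroxy-7a-methyl-2-oxo-2,4,5,6,7,7a-hexahydro-1H-indene-7-carboxylate, via trimethylsilyl dienol ether 16 (not isolated)
Conditions: TMSOTf, Et3N, CH2Cl2, 0 °C to rt; then mCPBA, NaHCO3, −20 °C; then citric acid, MeOH, 0 °C
Reagents that add atoms: mCPBA OOC(=O)c1cccc(Cl)c1
Why: Rubottom-type γ-oxidation: the thermodynamic heteroannular silyl dienol ether (C2=C3 and C3a=C4) is far more electron-rich than the side-chain alkene and should be attacked by the peracid at C4 along the axial trajectory on the face syn to the angular methyl group, as in the 6β-hydroxylation of steroidal 3,5-dienol ethers, which gives the axial alcohol cis to that methyl group.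

Step 11
Reactants: 17 tert-butyl rac-(1R,4S,7R,7aS)-1-[2-({[tert-butyl(dimethyl)silyl]oxy}methyl)prop-2-en-1-yl]-4-hydroxy-7a-methyl-2-oxo-2,4,5,6,7,7a-hexahydro-1H-indene-7-carboxylate
Product: 18 tert-butyl (1R,4S,7R,7aS)-1-[2-({[tert-butyl(dimethyl)silyl]oxy}methyl)prop-2-en-1-yl]-4-hydroxy-7a-methyl-2-oxo-2,4,5,6,7,7a-hexahydro-1H-indene-7-carboxylate
Conditions: Burkholderia cepacia lipase, vinyl acetate, tert-butyl methyl ether, 30 °C, stopped slightly beyond half conversion; chromatography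
Reagents that add atoms: none
Why: Lipase-catalysed kinetic resolution by acylation: by the empirical size rule for secondary alcohols (large group C3a, medium group C5) the (4R) enantiomer should be acetylated faster, so that the (4S) alcohol is recovered.

Step 12
Reactants: 19 (4S)-4-benzyl-3-propanoyl-1,3-oxazolidin-2-one
Product: 20 (4S)-4-benzyl-3-[(2R)-2-methylbutanoyl]-1,3-oxazolidin-2-one
Conditions: NaN(SiMe3)2, THF, −78 °C; iodoethane, −78 to −30 °C
Reagents that add atoms: iodoethane CCI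
Why: Evans alkylation: the chelated Z-enolate of the imide is ethylated on the face opposite the benzyl group, which sets the (R) centre.

Step 13
Reactants: 20 (4S)-4-benzyl-3-[(2R)-2-methylbutanoyl]-1,3-oxazolidin-2-one
Product: 21 (2R)-2-methylbutan-1-ol
Conditions: LiBH4, Et2O, H2O (1 equiv), 0 °C
Reagents that add atoms: none
Why: Reductive cleavage of the N-acyl oxazolidinone by borohydride gives the primary alcohol without touching the α-stereocentre.

Step 14
Reactants: 21 (2R)-2-methylbutan-1-ol, 22 2-(triphenyl-λ5-phosphanylidene)propanal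
Product: 24 (2E,4R)-2,4-dimethylhex-2-enal, via (2R)-2-methylbutanal 23 (not isolated)
Conditions: TEMPO (cat.), PhI(OAc)2, CH2Cl2, rt; then 22, 40 °C
Reagents that add atoms: none
Why: Oxoammonium-mediated oxidation to the volatile, configurationally labile aldehyde and Wittig reaction in the same flask with the stabilised ylide should give the E-enal under neutral conditions.

Step 15
Reactants: 24 (2E,4R)-2,4-dimethylhex-2-enal, 25 ethyl (2E)-4-(diethoxyphosphoryl)but-2-enoate
Product: 26 ethyl (2E,4E,6E,8R)-6,8-dimethyldeca-2,4,6-trienoate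
Conditions: LiN(SiMe3)2, THF, −78 °C; 24, −78 to 0 °C
Reagents that add atoms: none
Why: Horner–Wadsworth–Emmons reaction of the vinylogous phosphonate anion at the carbon next to phosphorus builds the new C4=C5 bond with E geometry and extends the enal to the E,E,E-trienoate.

Step 16
Reactants: 26 ethyl (2E,4E,6E,8R)-6,8-dimethyldeca-2,4,6-trienoate
Product: 27 (2E,4E,6E,8R)-6,8-dimethyldeca-2,4,6-trienoic acid
Conditions: LiOH, THF–MeOH–H2O, rt; then 1 M HCl
Reagents that add atoms: lithium hydroxide [Li+].[OH-]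
Why: Saponification of the ethyl ester leaves the remote stereocentre and the alkene geometry untouched.

Step 17
Reactants: 18 tert-butyl (1R,4S,7R,7aS)-1-[2-({[tert-butyl(dimethyl)silyl]oxy}methyl)prop-2-en-1-yl]-4-hydroxy-7a-methyl-2-oxo-2,4,5,6,7,7a-hexahydro-1H-indene-7-carboxylate, 27 (2E,4E,6E,8R)-6,8-dimethyldeca-2,4,6-trienoic acid
Product: 29 tert-butyl (1R,4S,7R,7aS)-1-[2-({[tert-butyl(dimethyl)silyl]oxy}methyl)prop-2-en-1-yl]-4-{[(2E,4E,6E,8R)-6,8-dimethyldeca-2,4,6-trienoyl]oxy}-7a-methyl-2-oxo-2,4,5,6,7,7a-hexahydro-1H-indene-7-carboxylate, via mixed anhydride 28 (not isolated)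
Conditions: 27, 2,4,6-trichlorobenzoyl chloride, Et3N, toluene, rt; then 18, DMAP, rt to 40 °C
Reagents that add atoms: none
Why: Yamaguchi esterification: acyl transfer from the mixed anhydride through the acylpyridinium ion to the axial C4 alcohol proceeds with retention at C4.

Step 18
Reactants: 29 tert-butyl (1R,4S,7R,7aS)-1-[2-({[tert-butyl(dimethyl)silyl]oxy}methyl)prop-2-en-1-yl]-4-{[(2E,4E,6E,8R)-6,8-dimethyldeca-2,4,6-trienoyl]oxy}-7a-methyl-2-oxo-2,4,5,6,7,7a-hexahydro-1H-indene-7-carboxylate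
Product: 30 (1R,4S,7R,7aS)-4-{[(2E,4E,6E,8R)-6,8-dimethyldeca-2,4,6-trienoyl]oxy}-1-[2-(hydroxymethyl)prop-2-en-1-yl]-7a-methyl-2-oxo-2,4,5,6,7,7a-hexahydro-1H-indene-7-carboxylic acid
Conditions: CF3CO2H–CH2Cl2 (1:4), anisole, 0 °C to rt; then aq. NaHCO3–MeOH, 0 °C, and acidification
Reagents that add atoms: none
Why: Acidolysis cleaves the tert-butyl ester through the tert-butyl cation and solvolyses the primary silyl ether, while the conjugated trienoate and the γ-acyloxy enone, which ionise poorly, should survive.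

Step 19
Reactants: 30 (1R,4S,7R,7aS)-4-{[(2E,4E,6E,8R)-6,8-dimethyldeca-2,4,6-trienoyl]oxy}-1-[2-(hydroxymethyl)prop-2-en-1-yl]-7a-methyl-2-oxo-2,4,5,6,7,7a-hexahydro-1H-indene-7-carboxylic acid
Product: 31 (1R,4S,7R,7aS)-4-{[(2E,4E,6E,8R)-6,8-dimethyldeca-2,4,6-trienoyl]oxy}-1-(2-formylprop-2-en-1-yl)-7a-methyl-2-oxo-2,4,5,6,7,7a-hexahydro-1H-indene-7-carboxylic acid
Conditions: Dess–Martin periodinane, NaHCO3, CH2Cl2, 0 °C to rt
Reagents that add atoms: none
Why: Dess–Martin oxidation of the only alcohol, a primary allylic one, gives the 2-substituted acrolein and tolerates the free carboxylic acid.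

Compound list
1 | tert-butyl methyl propanedioate | COC(=O)CC(=O)OC(C)(C)C | starting material
2 | 1-tert-butyl 3-methyl 2-(prop-2-en-1-yl)propanedioate | C=CCC(C(=O)OC)C(=O)OC(C)(C)C | intermediate
3 | 1-tert-butyl 3-methyl 2-(2-oxoethyl)propanedioate | O=CCC(C(=O)OC)C(=O)OC(C)(C)C | intermediate
4 | 3,4-dimethylcyclopent-2-en-1-one (racemic) | CC1CC(=O)C=C1C | starting material
5 | 4-bromo-3,4-dimethylcyclopent-2-en-1-one (racemic) | CC1=CC(=O)CC1(C)Br | intermediate
6 | 3,4-dimethylcyclopenta-2,4-dien-1-one | CC1=CC(=O)C=C1C | intermediate (not isolated)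
7 | 1-tert-butyl 3-methyl 2-(1,2-dimethyl-4-oxocyclopent-2-en-1-yl)-2-(2-oxoethyl)propanedioate (stereoisomer mixture) | CC1=CC(=O)CC1(C)C(CC=O)(C(=O)OC)C(=O)OC(C)(C)C | intermediate (not isolated)
8 | tert-butyl methyl 7a-methyl-2-oxo-2,6,7,7a-tetrahydro-1H-indene-7,7-dicarboxylate (racemic; both C7 epimers) | CC12CC(=O)C=C1C=CCC2(C(=O)OC)C(=O)OC(C)(C)C | intermediate
9 | tert-butyl rac-(7R,7aS)-7a-methyl-2-oxo-2,6,7,7a-tetrahydro-1H-indene-7-carboxylate | C1C(=O)C=C2C=CC[C@@H](C(=O)OC(C)(C)C)[C@@]21C | intermediate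
10 | tert-butyl rac-(7R,7aS)-7a-methyl-2-oxo-2,4,5,6,7,7a-hexahydro-1H-indene-7-carboxylate | C1C(=O)C=C2CCC[C@@H](C(=O)OC(C)(C)C)[C@@]21C | intermediate
11 | 2-methylidenepropane-1,3-diol | C=C(CO)CO | starting material
12 | 2-({[tert-butyl(dimethyl)silyl]oxy}methyl)prop-2-en-1-ol | C=C(CO)CO[Si](C)(C)C(C)(C)C | intermediate
13 | {[2-(bromomethyl)prop-2-en-1-yl]oxy}(tert-butyl)dimethylsilane | C=C(CBr)CO[Si](C)(C)C(C)(C)C | intermediate
14 | tert-butyl rac-(1S,7R,7aS)-1-[2-({[tert-butyl(dimethyl)silyl]oxy}methyl)prop-2-en-1-yl]-7a-methyl-2-oxo-2,4,5,6,7,7a-hexahydro-1H-indene-7-carboxylate (C1 epimer of 15) | C=C(CO[Si](C)(C)C(C)(C)C)C[C@@H]1C(=O)C=C2CCC[C@@H](C(=O)OC(C)(C)C)[C@@]21C | intermediate (not isolated)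
15 | tert-butyl rac-(1R,7R,7aS)-1-[2-({[tert-butyl(dimethyl)silyl]oxy}methyl)prop-2-en-1-yl]-7a-methyl-2-oxo-2,4,5,6,7,7a-hexahydro-1H-indene-7-carboxylate | C=C(CO[Si](C)(C)C(C)(C)C)C[C@H]1C(=O)C=C2CCC[C@@H](C(=O)OC(C)(C)C)[C@@]21C | intermediate
16 | tert-butyl rac-(1R,7R,7aS)-1-[2-({[tert-butyl(dimethyl)silyl]oxy}methyl)prop-2-en-1-yl]-7a-methyl-2-[(trimethylsilyl)oxy]-5,6,7,7a-tetrahydro-1H-indene-7-carboxylate | C=C(CO[Si](C)(C)C(C)(C)C)C[C@H]1C(O[Si](C)(C)C)=CC2=CCC[C@@H](C(=O)OC(C)(C)C)[C@@]21C | intermediate (not isolated)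
17 | tert-butyl rac-(1R,4S,7R,7aS)-1-[2-({[tert-butyl(dimethyl)silyl]oxy}methyl)prop-2-en-1-yl]-4-hydroxy-7a-methyl-2-oxo-2,4,5,6,7,7a-hexahydro-1H-indene-7-carboxylate (racemate, both enantiomers written) | C=C(CO[Si](C)(C)C(C)(C)C)C[C@H]1C(=O)C=C2[C@@H](O)CC[C@@H](C(=O)OC(C)(C)C)[C@@]21C.C=C(CO[Si](C)(C)C(C)(C)C)C[C@@H]1C(=O)C=C2[C@H](O)CC[C@H](C(=O)OC(C)(C)C)[C@]21C | intermediate
18 | tert-butyl (1R,4S,7R,7aS)-1-[2-({[tert-butyl(dimethyl)silyl]oxy}methyl)prop-2-en-1-yl]-4-hydroxy-7a-methyl-2-oxo-2,4,5,6,7,7a-hexahydro-1H-indene-7-carboxylate | C=C(CO[Si](C)(C)C(C)(C)C)C[C@H]1C(=O)C=C2[C@@H](O)CC[C@@H](C(=O)OC(C)(C)C)[C@@]21C | intermediate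
19 | (4S)-4-benzyl-3-propanoyl-1,3-oxazolidin-2-one | CCC(=O)N1[C@@H](Cc2ccccc2)COC1=O | starting material
20 | (4S)-4-benzyl-3-[(2R)-2-methylbutanoyl]-1,3-oxazolidin-2-one | CC[C@@H](C)C(=O)N1[C@@H](Cc2ccccc2)COC1=O | intermediate
21 | (2R)-2-methylbutan-1-ol | CC[C@@H](C)CO | intermediate
22 | 2-(triphenyl-λ5-phosphanylidene)propanal | CC(C=O)=P(c1ccccc1)(c1ccccc1)c1ccccc1 | starting material
23 | (2R)-2-methylbutanal | CC[C@@H](C)C=O | intermediate (not isolated)
24 | (2E,4R)-2,4-dimethylhex-2-enal | O=C/C(C)=C/[C@H](C)CC | intermediate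
25 | ethyl (2E)-4-(diethoxyphosphoryl)but-2-enoate | CCOC(=O)/C=C/CP(=O)(OCC)OCC | starting material
26 | ethyl (2E,4E,6E,8R)-6,8-dimethyldeca-2,4,6-trienoate | CCOC(=O)/C=C/C=C/C(C)=C/[C@H](C)CC | intermediate
27 | (2E,4E,6E,8R)-6,8-dimethyldeca-2,4,6-trienoic acid | OC(=O)/C=C/C=C/C(C)=C/[C@H](C)CC | intermediate
28 | (2E,4E,6E,8R)-6,8-dimethyldeca-2,4,6-trienoic 2,4,6-trichlorobenzoic anhydride | O=C(OC(=O)/C=C/C=C/C(C)=C/[C@H](C)CC)c1c(Cl)cc(Cl)cc1Cl | intermediate (not isolated)
29 | tert-butyl (1R,4S,7R,7aS)-1-[2-({[tert-butyl(dimethyl)silyl]oxy}methyl)prop-2-en-1-yl]-4-{[(2E,4E,6E,8R)-6,8-dimethyldeca-2,4,6-trienoyl]oxy}-7a-methyl-2-oxo-2,4,5,6,7,7a-hexahydro-1H-indene-7-carboxylate | C=C(CO[Si](C)(C)C(C)(C)C)C[C@H]1C(=O)C=C2[C@@H](OC(=O)/C=C/C=C/C(C)=C/[C@H](C)CC)CC[C@@H](C(=O)OC(C)(C)C)[C@@]21C | intermediate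
30 | (1R,4S,7R,7aS)-4-{[(2E,4E,6E,8R)-6,8-dimethyldeca-2,4,6-trienoyl]oxy}-1-[2-(hydroxymethyl)prop-2-en-1-yl]-7a-methyl-2-oxo-2,4,5,6,7,7a-hexahydro-1H-indene-7-carboxylic acid | C=C(CO)C[C@H]1C(=O)C=C2[C@@H](OC(=O)/C=C/C=C/C(C)=C/[C@H](C)CC)CC[C@@H](C(=O)O)[C@@]21C | intermediate
31 | (1R,4S,7R,7aS)-4-{[(2E,4E,6E,8R)-6,8-dimethyldeca-2,4,6-trienoyl]oxy}-1-(2-formylprop-2-en-1-yl)-7a-methyl-2-oxo-2,4,5,6,7,7a-hexahydro-1H-indene-7-carboxylic acid | C=C(C=O)C[C@H]1C(=O)C=C2[C@@H](OC(=O)/C=C/C=C/C(C)=C/[C@H](C)CC)CC[C@@H](C(=O)O)[C@@]21C | target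

Total step count: 19.
Longest linear sequence: 11 steps (steps 1, 2, 4, 5, 6, 9, 10, 11, 17, 18 and 19).

Steps most likely to fail

Step 4. The fully substituted malonate carbon may add too slowly to the methyl-bearing β-carbon, so that the transient dienone dimerises, or the aldol ring closure may run at C1 instead of at the C4 methyl group. The fallback sets out from 5 and uses a less hindered, secondary ester enolate and an aldehyde that is unmasked afterwards. Two equivalents of the lithium enolate of commercial tert-butyl pent-4-enoate (LiN(iPr)2, THF–DMPU, −78 °C; the first equivalent eliminates HBr) should add 1,4 to the dienone and give tert-butyl 2-(1,2-dimethyl-4-oxocyclopent-2-en-1-yl)pent-4-enoate F1. Ozonolysis of the terminal alkene (O3, then Me2S) gives tert-butyl 2-(1,2-dimethyl-4-oxocyclopent-2-en-1-yl)-4-oxobutanoate F2, and pyrrolidinium acetate (toluene, 60 °C) closes the six-membered ring by the same vinylogous aldol condensation. The route is rejoined at 9, so that step 5 is not needed.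

Step 10. The peracid may attack the dienol ether on the face away from the angular methyl group, or the axial alcohol may epimerise through the dienol during work-up, so that the equatorial C4 epimer prevails. The fallback sets out from 15. The same oxidation then delivers tert-butyl rac-(1R,4R,7R,7aS)-1-[2-({[tert-butyl(dimethyl)silyl]oxy}methyl)prop-2-en-1-yl]-4-hydroxy-7a-methyl-2-oxo-2,4,5,6,7,7a-hexahydro-1H-indene-7-carboxylate F3. A Mitsunobu reaction with 4-nitrobenzoic acid (PPh3, diisopropyl azodicarboxylate, toluene, 0 °C) inverts C4 and gives tert-butyl rac-(1R,4S,7R,7aS)-1-[2-({[tert-butyl(dimethyl)silyl]oxy}methyl)prop-2-en-1-yl]-7a-methyl-4-[(4-nitrobenzoyl)oxy]-2-oxo-2,4,5,6,7,7a-hexahydro-1H-indene-7-carboxylate F4. Mild methanolysis (K2CO3, MeOH, 0 °C) returns to 17.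

Step 11. The lipase may not accept the hindered axial alcohol, or may acylate both enantiomers at similar rates. The fallback sets out from racemic 17, which is esterified with 27 as in step 17. The wanted ester 29 is then separated by preparative HPLC from its diastereomer tert-butyl (1S,4R,7S,7aR)-1-[2-({[tert-butyl(dimethyl)silyl]oxy}methyl)prop-2-en-1-yl]-4-{[(2E,4E,6E,8R)-6,8-dimethyldeca-2,4,6-trienoyl]oxy}-7a-methyl-2-oxo-2,4,5,6,7,7a-hexahydro-1H-indene-7-carboxylate F5, and the route continues from 29.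

Further compounds
F1 | step 4 | tert-butyl 2-(1,2-dimethyl-4-oxocyclopent-2-en-1-yl)pent-4-enoate (stereoisomer mixture) | C=CCC(C(=O)OC(C)(C)C)C1(C)CC(=O)C=C1C
F2 | step 4 | tert-butyl 2-(1,2-dimethyl-4-oxocyclopent-2-en-1-yl)-4-oxobutanoate (stereoisomer mixture) | O=CCC(C(=O)OC(C)(C)C)C1(C)CC(=O)C=C1C
F3 | step 10 | tert-butyl rac-(1R,4R,7R,7aS)-1-[2-({[tert-butyl(dimethyl)silyl]oxy}methyl)prop-2-en-1-yl]-4-hydroxy-7a-methyl-2-oxo-2,4,5,6,7,7a-hexahydro-1H-indene-7-carboxylate | C=C(CO[Si](C)(C)C(C)(C)C)C[C@H]1C(=O)C=C2[C@H](O)CC[C@@H](C(=O)OC(C)(C)C)[C@@]21C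
F4 | step 10 | tert-butyl rac-(1R,4S,7R,7aS)-1-[2-({[tert-butyl(dimethyl)silyl]oxy}methyl)prop-2-en-1-yl]-7a-methyl-4-[(4-nitrobenzoyl)oxy]-2-oxo-2,4,5,6,7,7a-hexahydro-1H-indene-7-carboxylate | C=C(CO[Si](C)(C)C(C)(C)C)C[C@H]1C(=O)C=C2[C@@H](OC(=O)c3ccc(cc3)[N+](=O)[O-])CC[C@@H](C(=O)OC(C)(C)C)[C@@]21C
F5 | step 11 | tert-butyl (1S,4R,7S,7aR)-1-[2-({[tert-butyl(dimethyl)silyl]oxy}methyl)prop-2-en-1-yl]-4-{[(2E,4E,6E,8R)-6,8-dimethyldeca-2,4,6-trienoyl]oxy}-7a-methyl-2-oxo-2,4,5,6,7,7a-hexahydro-1H-indene-7-carboxylate | C=C(CO[Si](C)(C)C(C)(C)C)C[C@@H]1C(=O)C=C2[C@H](OC(=O)/C=C/C=C/C(C)=C/[C@H](C)CC)CC[C@H](C(=O)OC(C)(C)C)[C@]21C
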